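All four C–Br bonds are disconnected at once, back to a bromine-free diaryl ether. Ring A carries bromine at C2 and C4, the two open positions that a C1 oxygen activates. Ring B carries it at C4' and C6', which the C2' hydroxyl cannot activate but which both adjoin the hydrogen-bearing C5'. A free C1 phenol and a temporary C5' amine should therefore guide bromine to all four carbons in one operation, while a mesylate silences the C2' oxygen. The precursor, 4-amino-2-(2-hydroxyphenoxy)phenyl methanesulfonate, is built regiospecifically from 4-nitrocatechol and 2-fluorobenzaldehyde. O-methylation, reductive deamination and mesylate hydrolysis finish the target.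

Key step: step 5

Remark on locants (assumption): ring A is the methoxy ring (C1 OMe, C2 and C4 Br, C6 bridging oxygen). Ring B is the phenol ring (C1' bridging oxygen, C2' OH, C4' and C6' Br). The target has no stereocentre.

Design points:
- The two ring oxygens are differentiated from step 1, so no mononitration or selective sulfonylation of a symmetric bisphenol is needed.
- Hydrogenation comes before any C–Br bond exists.
- Nitrophenol 8 never meets base.
- The ring A phenol is capped before the diazonium ion is formed.
- The final hydrolysis is run without alcohol.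

Step 1
Reactants: 1 4-nitrocatechol (4-nitrobenzene-1,2-diol, 1.1 equiv); 2 2-fluorobenzaldehyde
Product: 3 2-(2-hydroxy-5-nitrophenoxy)benzaldehyde
Conditions: K2CO3 (3 equiv), DMSO, N2, 100 °C; then aq. HCl
Reagents that add atoms: none
Why: Nucleophilic aromatic substitution of the fluoride ortho to the formyl group by the catecholate dianion, whose more basic and more nucleophilic oxygen is the one meta to the nitro group, while any ether formed at the other oxygen should be funnelled to 3 by a Smiles rearrangement at the formyl-activated ipso carbon because 3 releases the more stable para-nitrophenoxide.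

Step 2
Reactants: 3 2-(2-hydroxy-5-nitrophenoxy)benzaldehyde; 4 methanesulfonyl chloride
Product: 5 2-(2-formylphenoxy)-4-nitrophenyl methanesulfonate
Conditions: MsCl (1.2 equiv), Et3N (1.5 equiv), CH2Cl2, 0 °C
Reagents that add atoms: methanesulfonyl chloride (4), CS(=O)(=O)Cl
Why: O-Sulfonylation of the only hydroxyl group present places the mesyl group on the C2' oxygen without competition, and the aldehyde and nitro groups are inert to these conditions.

Step 3
Reactants: 5 2-(2-formylphenoxy)-4-nitrophenyl methanesulfonate; 6 3-chloroperoxybenzoic acid (mCPBA)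
Product: 8 2-(2-hydroxyphenoxy)-4-nitrophenyl methanesulfonate, via aryl formate 7 (not isolated)
Conditions: mCPBA (1.5 equiv), CH2Cl2, rt to 40 °C; then MeOH, cat. HCl, rt
Reagents that add atoms: 3-chloroperoxybenzoic acid (6), OOC(=O)c1cccc(Cl)c1
Why: Baeyer–Villiger oxidation of an ortho-aryloxybenzaldehyde, in which the oxygen-substituted aryl group migrates in the Criegee adduct, followed by acid-catalysed transesterification of the formate, frees the ring A phenol without forming its phenoxide next to the nitro-activated mesylate, where base could close a dibenzodioxin or shift the mesyl group.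

Step 4
Reactants: 8 2-(2-hydroxyphenoxy)-4-nitrophenyl methanesulfonate
Product: 9 4-amino-2-(2-hydroxyphenoxy)phenyl methanesulfonate
Conditions: H2 (1 atm), 5% Pd/C, EtOAc, rt
Reagents that add atoms: none
Why: Catalytic hydrogenation of an aromatic nitro group under neutral conditions leaves the aryl mesylate, phenol and diaryl ether intact and at the same time removes the activation of C2' towards nucleophiles.

Step 5
Reactants: 9 4-amino-2-(2-hydroxyphenoxy)phenyl methanesulfonate; 10 bromine
Product: 11 4-amino-3,5-dibromo-2-(3,5-dibromo-2-hydroxyphenoxy)phenyl methanesulfonate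
Conditions: Br2 (4.1 equiv), NaOAc (4.5 equiv), AcOH, 10 °C to rt; aq. NaHSO3 quench
Reagents that add atoms: bromine (10), BrBr
Why: Mechanistically this is a fourfold electrophilic aromatic substitution in which the two donor-activated rings attack molecular bromine, each sigma complex is stabilised by a nitrogen or oxygen lone pair, and acetate takes up the proton. The closest known reactions are the exhaustive ortho/para bromination of phenols (guaiacol to its 4,6-dibromide) and the 2,6-dibromination of para-substituted anilines in acetic acid. The step needs site selectivity, and on ring B the C5' nitrogen is by far the strongest donor, its para carbon C2' is occupied, its ortho carbons C4' and C6' are reinforced by the bridging oxygen, and C3' is meta to both donors and adjacent to the electron-withdrawing mesyloxy group. On ring A the free hydroxyl dominates over the aryloxy oxygen, whose lone pair is shared with ring B, so bromine should enter at C4 and C2, after which the ring is too deactivated for attack at C3 or C5. No ring is closed and no stereocentre is created. The mesylate also blocks oxidation of ring B to a quinone imine, and the bisulfite quench returns any bromocyclohexadienone formed by ipso attack to the phenol.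

Step 6
Reactants: 11 4-amino-3,5-dibromo-2-(3,5-dibromo-2-hydroxyphenoxy)phenyl methanesulfonate; 12 iodomethane
Product: 13 4-amino-3,5-dibromo-2-(3,5-dibromo-2-methoxyphenoxy)phenyl methanesulfonate
Conditions: MeI (1.2 equiv), K2CO3 (1.5 equiv), acetone, rt
Reagents that add atoms: iodomethane (12), CI
Why: Williamson O-methylation of the acidic dibromophenol, which the doubly ortho-brominated and weakly nucleophilic aniline nitrogen cannot rival, caps the one internal nucleophile that could later close a dibenzodioxin onto the diazonium-activated C2' or C6'.

Step 7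
Reactants: 13 4-amino-3,5-dibromo-2-(3,5-dibromo-2-methoxyphenoxy)phenyl methanesulfonate
Product: 15 3,5-dibromo-2-(3,5-dibromo-2-methoxyphenoxy)phenyl methanesulfonate, via diazonium hydrogen sulfate 14 (not isolated)
Conditions: NaNO2 (1.2 equiv) in conc. H2SO4, then 13 in AcOH, 0–10 °C; then 50% aq. H3PO2 (10 equiv), 0 °C to rt
Reagents that add atoms: sodium nitrite, [Na+].[O-]N=O, and sulfuric acid, OS(=O)(=O)O (both enter intermediate 14 only; nothing but hydrogen stays in 15)
Why: Diazotisation of the weakly basic 2,6-dibromoaniline with nitrosylsulfuric acid followed by hydrodediazoniation with hypophosphorous acid (radical chain with hydrogen-atom transfer from the P–H bond) is the classical removal of an amino director from polybromoanilines, and the chloride-free acid avoids halogen exchange at the activated ortho bromines.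

Step 8
Reactants: 15 3,5-dibromo-2-(3,5-dibromo-2-methoxyphenoxy)phenyl methanesulfonate
Product: 16 3,5-dibromo-2-(3,5-dibromo-2-methoxyphenoxy)phenol (target, CNP0332008.0)
Conditions: NaOH (4 equiv), 1,4-dioxane/H2O, 70 °C; then aq. HCl
Reagents that add atoms: none
Why: Alkaline hydrolysis of the aryl sulfonate with S–O cleavage liberates the C2' phenoxide while the unactivated aryl bromides, methyl ether and diaryl ether are inert, and the alcohol-free medium excludes formation of an alkyl mesylate that could alkylate the phenoxide.

Compound list
1 | 4-nitrocatechol | Oc1ccc(cc1O)[N+](=O)[O-] | starting material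
2 | 2-fluorobenzaldehyde | O=Cc1ccccc1F | starting material
3 | 2-(2-hydroxy-5-nitrophenoxy)benzaldehyde | O=Cc1ccccc1Oc1cc(ccc1O)[N+](=O)[O-] | intermediate
4 | methanesulfonyl chloride | CS(=O)(=O)Cl | starting material
5 | 2-(2-formylphenoxy)-4-nitrophenyl methanesulfonate | CS(=O)(=O)Oc1ccc(cc1Oc1ccccc1C=O)[N+](=O)[O-] | intermediate
6 | 3-chloroperoxybenzoic acid | OOC(=O)c1cccc(Cl)c1 | starting material
7 | 2-[2-(formyloxy)phenoxy]-4-nitrophenyl methanesulfonate (not isolated) | CS(=O)(=O)Oc1ccc(cc1Oc1ccccc1OC=O)[N+](=O)[O-] | intermediate
8 | 2-(2-hydroxyphenoxy)-4-nitrophenyl methanesulfonate | CS(=O)(=O)Oc1ccc(cc1Oc1ccccc1O)[N+](=O)[O-] | intermediate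
9 | 4-amino-2-(2-hydroxyphenoxy)phenyl methanesulfonate | CS(=O)(=O)Oc1ccc(N)cc1Oc1ccccc1O | intermediate
10 | bromine | BrBr | starting material
11 | 4-amino-3,5-dibromo-2-(3,5-dibromo-2-hydroxyphenoxy)phenyl methanesulfonate | CS(=O)(=O)Oc1cc(Br)c(N)c(Br)c1Oc1cc(Br)cc(Br)c1O | intermediate
12 | iodomethane | CI | starting material
13 | 4-amino-3,5-dibromo-2-(3,5-dibromo-2-methoxyphenoxy)phenyl methanesulfonate | CS(=O)(=O)Oc1cc(Br)c(N)c(Br)c1Oc1cc(Br)cc(Br)c1OC | intermediate
14 | 2,6-dibromo-3-(3,5-dibromo-2-methoxyphenoxy)-4-(methanesulfonyloxy)benzenediazonium hydrogen sulfate (not isolated) | CS(=O)(=O)Oc1cc(Br)c([N+]#N)c(Br)c1Oc1cc(Br)cc(Br)c1OC.OS(=O)(=O)[O-] | intermediate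
15 | 3,5-dibromo-2-(3,5-dibromo-2-methoxyphenoxy)phenyl methanesulfonate | CS(=O)(=O)Oc1cc(Br)cc(Br)c1Oc1cc(Br)cc(Br)c1OC | intermediate
16 | 3,5-dibromo-2-(3,5-dibromo-2-methoxyphenoxy)phenol | COc1c(Br)cc(Br)cc1Oc1c(O)cc(Br)cc1Br | target

Total step count: 8. Longest linear sequence: 8 steps (from 1 or 2 to 16).

Steps most likely to fail

Step 5 (key step). Bromine uptake may stall before the crowded C6' and C2 positions are filled, or the excess oxidant needed to complete it may degrade the electron-rich aminoarene. The fallback brominates the two rings in separate operations.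
- It sets out from 8. Br2 (2 equiv) in AcOH should touch only ring A, because ring B is switched off by the nitro and mesyloxy groups. This gives 2-(3,5-dibromo-2-hydroxyphenoxy)-4-nitrophenyl methanesulfonate F1.
- Reduction with Fe powder and NH4Cl in aqueous EtOH, which spares C–Br bonds, gives 4-amino-2-(3,5-dibromo-2-hydroxyphenoxy)phenyl methanesulfonate F2.
- A second treatment with Br2 (2 equiv) in AcOH fills C4' and C6' under the amine and comes back to the route at 11.

Step 3. Hydride may migrate instead of aryl in the Criegee adduct, because the aryloxy donor is weakened by the electron-poor ring B, and the aldehyde would then be over-oxidised. The fallback masks the ring A phenol as a methyl ketone, where the only competitor is the poorly migrating methyl group.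
- It sets out from 1. Nucleophilic aromatic substitution on commercial 2'-fluoroacetophenone (K2CO3, DMSO, 110 °C) gives 1-[2-(2-hydroxy-5-nitrophenoxy)phenyl]ethan-1-one F3.
- Mesylation with 4 and Et3N gives 2-(2-acetylphenoxy)-4-nitrophenyl methanesulfonate F4.
- Baeyer–Villiger oxidation with trifluoroperacetic acid (urea–H2O2, (CF3CO)2O, Na2HPO4, CH2Cl2) gives 2-[2-(methanesulfonyloxy)-5-nitrophenoxy]phenyl acetate F5.
- Acid-catalysed methanolysis comes back to the route at 8.

Step 1. Arylation may occur through the less basic oxygen without later equilibration, a second arylation may follow, or the catecholate may be oxidised by air. The fallback uses a ring B building block whose C2' oxygen is already capped.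
- It sets out from 2. Substitution with commercial 2-methoxy-5-nitrophenol (K2CO3, DMF, 110 °C) gives 2-(2-methoxy-5-nitrophenoxy)benzaldehyde F6.
- Nucleophilic demethylation of the methoxy group para to the nitro group with LiCl in hot DMF, then acidification, comes back to the route at 3.

Further compounds
F1 | step 5 | 2-(3,5-dibromo-2-hydroxyphenoxy)-4-nitrophenyl methanesulfonate | CS(=O)(=O)Oc1ccc(cc1Oc1cc(Br)cc(Br)c1O)[N+](=O)[O-]
F2 | step 5 | 4-amino-2-(3,5-dibromo-2-hydroxyphenoxy)phenyl methanesulfonate | CS(=O)(=O)Oc1ccc(N)cc1Oc1cc(Br)cc(Br)c1O
F3 | step 3 | 1-[2-(2-hydroxy-5-nitrophenoxy)phenyl]ethan-1-one | CC(=O)c1ccccc1Oc1cc(ccc1O)[N+](=O)[O-]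
F4 | step 3 | 2-(2-acetylphenoxy)-4-nitrophenyl methanesulfonate | CS(=O)(=O)Oc1ccc(cc1Oc1ccccc1C(C)=O)[N+](=O)[O-]
F5 | step 3 | 2-[2-(methanesulfonyloxy)-5-nitrophenoxy]phenyl acetate | CC(=O)Oc1ccccc1Oc1cc(ccc1OS(C)(=O)=O)[N+](=O)[O-]
F6 | step 1 | 2-(2-methoxy-5-nitrophenoxy)benzaldehyde | COc1ccc(cc1Oc1ccccc1C=O)[N+](=O)[O-]
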